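**Retrosynthetic overview**

1. Target 26 is reached from diol 15 and acid 20 by an end game on the periphery only: C2 esterification, Markovnikov hydrocarboxylation of a C1 ethynyl group to the acrylic acid, SeO2 hydroxylation at C6, acetylation, desilylation. Naphthalene locants are used throughout: C1 carries the acrylic acid, C2 the ester oxygen, C4 the methyl carbinol, C6 the acetate, C7=C8 is the ring alkene, C4a/C8a are the ring fusion.
2. Diol 15 comes from bicyclic enone keto ester 9: one ring B cyclohexenone (C2=O, C3=C4) with a removable allyl ester at C1 supplies the C4 carbinol (epoxidation, then reduction), the C1 stereocentre (alkynylation, then decarboxylative protonation) and the C2 carbinol (directed reduction).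
3. Key disconnection: ring B of 9 is cut at C1–C8a and C3=C4, a [3+3] Michael/intramolecular Horner–Wadsworth–Emmons annulation of achiral dienone 4 with phosphono keto ester 7. The enabling feature is the 1,3-dioxygenated C2/C4 pair of ring B with the fusion carbon C8a β to C4: C8a–C4a–C4 is an acetylcyclohexene (1,3-dielectrophile) and C1–C2–C3 an acetone unit (1,3-dinucleophile).
4. Ring order: ring A first (Diels–Alder of isoprene with butynone), ring B second in the key step. Only C8a is set by a catalyst; C4a, C4, C1, C2 and C6 are relayed from it by substrate control.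

Key step: step 4

Conventions: β is the face of the bicycle that carries the two ring-fusion hydrogens (4a-H, 8a-H), α the opposite face; the absolute configuration is the one written in the SMILES strings.
Assumption: the sense of induction of the quinine-derived primary amine at C8a follows the usual iminium model for enones; if it is opposite on this dienone, the quinidine-derived pseudoenantiomer is used and nothing else changes.
Assumption: compounds 1, 2, 5, 6, 10 and 16 are bought.

**Route**

Step 1
Reactants: 1 isoprene (2-methylbuta-1,3-diene); 2 but-3-yn-2-one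
Product: 3 1-(4-methylcyclohexa-1,4-dien-1-yl)ethan-1-one
Conditions: Et2AlCl (0.2 equiv), CH2Cl2, −20 °C to rt
Reagents that add atoms: none
Why: Lewis-acid-promoted Diels–Alder reaction of a 2-substituted diene with an ynone, which should give the "para" 1,4-cyclohexadiene (the terminus of isoprene with the largest HOMO coefficient bonds to the β-carbon of the ynone); ring A is closed and no stereocentre is formed.

Step 2
Reactants: 3 1-(4-methylcyclohexa-1,4-dien-1-yl)ethan-1-one
Product: 4 1-(4-methylcyclohexa-1,3-dien-1-yl)ethan-1-one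
Conditions: DBU (0.2 equiv), CH2Cl2, rt, argon
Reagents that add atoms: none
Why: Base-mediated prototropic isomerisation: DBU removes a doubly allylic γ-proton and the extended dienolate is reprotonated at its ε-carbon, which should move the isolated alkene into linear conjugation (thermodynamic 2,4-dienone, no stereocentre).

Step 3
Reactants: 5 diethyl (2-oxopropyl)phosphonate; 6 diallyl carbonate
Product: 7 allyl 4-(diethoxyphosphoryl)-3-oxobutanoate
Conditions: LiN(iPr)2 (3.1 equiv), THF, −78 °C; then 6, −78 to 0 °C; aq. NH4Cl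
Reagents that add atoms: none
Why: Claisen-type C-acylation of the dianion of a β-keto phosphonate, whose terminal γ-carbanion is the more nucleophilic site; the third equivalent of base absorbs the more acidic product so that it is not acylated twice.

Step 4
Reactants: 4 1-(4-methylcyclohexa-1,3-dien-1-yl)ethan-1-one; 7 allyl 4-(diethoxyphosphoryl)-3-oxobutanoate
Product: 9 allyl cis-4,7-dimethyl-2-oxo-1,2,4a,5,6,8a-hexahydronaphthalene-1-carboxylate, via Michael adduct 8 (not isolated)
Conditions: 9-amino-9-deoxy-epi-quinine (20 mol %), 2-fluorobenzoic acid (40 mol %), toluene, 40 °C; then Cs2CO3 (2.5 equiv), MeCN, rt, same flask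
Reagents that add atoms: none
Why: The primary amine condenses with the acetyl group of 4 to a conjugated iminium ion, and the enol of the β-keto ester of 7 (its C2, far more acidic than the phosphonate CH2) adds 1,4 to the ring CH (the future C8a) on the face dictated by the catalyst ion pair, 1,6-addition being blocked by the methyl-bearing diene terminus; protonation at the future C4a and hydrolysis give 8. Cs2CO3 then generates the phosphonate carbanion, which adds to the ring-bound acetyl carbonyl in a 6-(enolendo)-exo-trig closure and expels diethyl phosphate (intramolecular Horner–Wadsworth–Emmons), so the second bond is formed as the C3=C4 alkene of ring B and only the phosphonate carbon, never the acetyl methyl, can be the second nucleophile. The closest known reaction type is the tandem Michael/intramolecular Horner–Wadsworth–Emmons cyclohexenone annulation of 4-phosphono-3-oxobutanoates with enones and enals (a Robinson-type [3+3] annulation), here preceded by an amine-catalysed enantioselective Michael step. C8a is set by the catalyst; C4a, now the γ-position of the new enone, equilibrates through the extended dienolate under the carbonate and should settle cis, because A(1,2) strain between the C4 methyl and the C4a–C5 bond forces that bond axial, which a trans ring fusion cannot accommodate; C1 is a labile β-keto ester centre of no consequence. The step needs 1,4- over 1,6-regioselectivity, facial control at C8a and the order Michael before olefination; these are secured by the methyl group at the diene terminus, the chiral amine and the acidity order of the two CH2 groups of 7.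

Step 5
Reactants: 9 allyl cis-4,7-dimethyl-2-oxo-1,2,4a,5,6,8a-hexahydronaphthalene-1-carboxylate; 10 1-[(trimethylsilyl)ethynyl]-1,2-benziodoxol-3(1H)-one (TMS-EBX)
Product: 11 allyl 1β-ethynyl-4,7-dimethyl-2-oxo-1,2,4a,5,6,8a-hexahydronaphthalene-1α-carboxylate
Conditions: Bu4NF (1.3 equiv), THF, −78 °C
Reagents that add atoms: none
Why: Electrophilic α-alkynylation of a β-keto ester enolate with an ethynylbenziodoxolone (fluoride frees the ethynyl hypervalent iodine reagent and forms the enolate) should give the quaternary C1 centre with the alkyne entering anti to the adjacent C8a–C8 bond (β face); this configuration is erased in step 8 and serves only to remove the acidic C1–H during the basic steps.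

Step 6
Reactants: 11 allyl 1β-ethynyl-4,7-dimethyl-2-oxo-1,2,4a,5,6,8a-hexahydronaphthalene-1α-carboxylate
Product: 12 allyl 3β,4β-epoxy-1β-ethynyl-4,7-dimethyl-2-oxo-1,2,3,4,4a,5,6,8a-octahydronaphthalene-1α-carboxylate
Conditions: t-BuOOH (3 equiv), DBU (1.5 equiv), CH2Cl2, 0 °C to rt
Reagents that add atoms: tert-butyl hydroperoxide, CC(C)(C)OO
Why: Weitz–Scheffer nucleophilic epoxidation of the only enone: the peroxide anion adds to C4 trans to the substituent on the neighbouring γ-carbon (the α-oriented C4a–C5 bond), as conjugate additions to 4-substituted cyclohexenones do, so the oxygen should end on the β face, while the electron-rich C7=C8 alkene and the alkyne are not touched.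

Step 7
Reactants: 12 allyl 3β,4β-epoxy-1β-ethynyl-4,7-dimethyl-2-oxo-1,2,3,4,4a,5,6,8a-octahydronaphthalene-1α-carboxylate
Product: 13 allyl 1β-ethynyl-4β-hydroxy-4,7-dimethyl-2-oxo-1,2,3,4,4a,5,6,8a-octahydronaphthalene-1α-carboxylate
Conditions: SmI2 (2.5 equiv), THF/MeOH, −78 °C
Reagents that add atoms: none
Why: Single-electron reduction of the α,β-epoxy ketone by SmI2 cleaves the Cα–O bond (C3–O) and protonation of the samarium enolate gives the β-hydroxy ketone, so the C4 carbinol keeps the β-oxygen set in step 6.

Step 8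
Reactants: 13 allyl 1β-ethynyl-4β-hydroxy-4,7-dimethyl-2-oxo-1,2,3,4,4a,5,6,8a-octahydronaphthalene-1α-carboxylate
Product: 15 1α-ethynyl-4,7-dimethyl-1,2,3,4,4a,5,6,8a-octahydronaphthalene-2α,4β-diol, via ynone 14 (not isolated)
Conditions: Pd2(dba)3 (2.5 mol %), PPh3 (10 mol %), Meldrum's acid (2.5 equiv), 1,4-dioxane, rt; then Me4NBH(OAc)3 (5 equiv), MeCN/AcOH, −30 to 0 °C
Reagents that add atoms: none
Why: Tsuji-type deallylative decarboxylation by zerovalent palladium gives the C1 enol, whose kinetic protonation anti to the neighbouring C8a–C8 bond should put H-1 on the β face and the slim ethynyl group α (axial), and the Evans–Saksena reduction then delivers hydride from the C4 alkoxyborohydride to the β face of C2 (1,3-anti diol, H-2 β and cis to H-1), the Felkin–Anh preference for attack anti to the ethynyl group acting in the same sense.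

Step 9
Reactants: 16 but-2-yne-1,4-diol
Product: 17 (E)-2-(tributylstannyl)but-2-ene-1,4-diol
Conditions: Bu3SnH (1.1 equiv), PdCl2(PPh3)2 (1 mol %), THF, rt
Reagents that add atoms: tributylstannane, CCCC[SnH](CCCC)CCCC
Why: Palladium-catalysed hydrostannation of an alkyne is a syn addition, so tin and hydrogen end cis and the two hydroxymethyl groups cis, which fixes the alkene geometry of the side chain.

Step 10
Reactants: 17 (E)-2-(tributylstannyl)but-2-ene-1,4-diol
Product: 18 (E)-1,4-bis(tert-butyldimethylsilyloxy)-2-(tributylstannyl)but-2-ene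
Conditions: TBSCl (2.3 equiv), imidazole, DMF, rt
Reagents that add atoms: tert-butyldimethylsilyl chloride, CC(C)(C)[Si](C)(C)Cl
Why: Standard silylation of two primary alcohols; the alkene geometry is not affected.

Step 11
Reactants: 18 (E)-1,4-bis(tert-butyldimethylsilyloxy)-2-(tributylstannyl)but-2-ene
Product: 20 (E)-4-(tert-butyldimethylsilyloxy)-2-[(tert-butyldimethylsilyloxy)methyl]but-2-enoic acid, via vinyllithium 19 (not isolated)
Conditions: n-BuLi (1.1 equiv), THF, −78 °C; CO2 (gas), −78 °C; cold aq. HCl to pH 3
Reagents that add atoms: carbon dioxide, O=C=O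
Why: Tin–lithium exchange of a vinylstannane and carboxylation of the vinyllithium both proceed with retention of alkene geometry, which should give the (E)-acid with the two silyloxymethyl groups cis; the low temperature suppresses β-elimination of the allylic silyloxy group.

Step 12
Reactants: 15 1α-ethynyl-4,7-dimethyl-1,2,3,4,4a,5,6,8a-octahydronaphthalene-2α,4β-diol; 20 (E)-4-(tert-butyldimethylsilyloxy)-2-[(tert-butyldimethylsilyloxy)methyl]but-2-enoic acid
Product: 22 1α-ethynyl-4β-hydroxy-4,7-dimethyl-1,2,3,4,4a,5,6,8a-octahydronaphthalen-2α-yl (E)-4-(tert-butyldimethylsilyloxy)-2-[(tert-butyldimethylsilyloxy)methyl]but-2-enoate, via mixed anhydride 21 (not isolated)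
Conditions: 2,4,6-trichlorobenzoyl chloride, Et3N, toluene, rt; then 15, DMAP, rt
Reagents that add atoms: none
Why: Yamaguchi esterification acylates the equatorial secondary C2 alcohol and leaves the hindered tertiary C4 alcohol untouched; no stereocentre changes and the (E)-enoate is the stable geometry.

Step 13
Reactants: 22 the C2 ester bearing the C1 ethynyl group
Product: 23 2-[2α-{(E)-4-(tert-butyldimethylsilyloxy)-2-[(tert-butyldimethylsilyloxy)methyl]but-2-enoyloxy}-4β-hydroxy-4,7-dimethyl-1,2,3,4,4a,5,6,8a-octahydronaphthalen-1α-yl]prop-2-enoic acid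
Conditions: Pd(OAc)2 (5 mol %), Xantphos (10 mol %), HCO2H (3 equiv), Ac2O (0.2 equiv), toluene, 80 °C
Reagents that add atoms: formic acid, O=CO
Why: Palladium-catalysed hydrocarboxylation of a terminal alkyne with formic acid as the source of hydride and CO: Markovnikov hydropalladation, CO insertion and hydrolysis should give the 2-substituted acrylic acid directly, with C1 (no longer enolisable) untouched and the C2 oxygen already acylated so that no lactone can form.

Step 14
Reactants: 23 the acrylic acid
Product: 24 the 6β-hydroxy derivative of 23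
Conditions: SeO2 (0.5 equiv), t-BuOOH (2 equiv), CH2Cl2, rt
Reagents that add atoms: selenium dioxide, O=[Se]=O (catalytic oxygen carrier); tert-butyl hydroperoxide, CC(C)(C)OO (terminal oxidant)
Why: Catalytic Riley oxidation (ene reaction of SeO2 at the less substituted alkene carbon C8, then 2,3-sigmatropic shift) hydroxylates the ring CH2 next to the methyl-bearing alkene carbon; the reagent should approach C8 anti to the C8a–C1 bond, on the convex β face, and the suprafacial shift hands the oxygen to C6 on that same face, while the two electron-poor alkenes are inert.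

Step 15
Reactants: 24 the 6β-alcohol
Product: 25 the 6β-acetate (bis-silyl ether of the target)
Conditions: Ac2O (1.5 equiv), pyridine, DMAP (5 mol %), CH2Cl2, 0 °C; aq. NaHCO3 work-up
Reagents that add atoms: acetic anhydride, CC(=O)OC(C)=O
Why: Acetylation of the secondary allylic C6 alcohol; the tertiary C4 alcohol is too hindered to react, and any mixed anhydride formed at the carboxylic acid is hydrolysed in the aqueous work-up.

Step 16
Reactants: 25 the 6β-acetate (bis-silyl ether of the target)
Product: 26 target acid
Conditions: HF·pyridine, THF/pyridine, 0 °C to rt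
Reagents that add atoms: none
Why: Fluoride cleaves the two primary silyl ethers under buffered conditions that should leave the allylic acetate, both esters, the acrylic acid and the tertiary alcohol intact.

**Compound list**

1 | isoprene (2-methylbuta-1,3-diene) | C=CC(C)=C | starting material
2 | but-3-yn-2-one | CC(=O)C#C | starting material
3 | 1-(4-methylcyclohexa-1,4-dien-1-yl)ethan-1-one | CC(=O)C1=CCC(C)=CC1 | intermediate
4 | 1-(4-methylcyclohexa-1,3-dien-1-yl)ethan-1-one | CC(=O)C1=CC=C(C)CC1 | intermediate
5 | diethyl (2-oxopropyl)phosphonate | CCOP(=O)(CC(C)=O)OCC | starting material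
6 | diallyl carbonate | C=CCOC(=O)OCC=C | starting material
7 | allyl 4-(diethoxyphosphoryl)-3-oxobutanoate | CCOP(=O)(CC(=O)CC(=O)OCC=C)OCC | intermediate
8 | allyl 2-(cis-6-acetyl-3-methylcyclohex-2-en-1-yl)-4-(diethoxyphosphoryl)-3-oxobutanoate (Michael adduct; C2 of the butanoate labile) | C=CCOC(=O)C(C(=O)CP(=O)(OCC)OCC)[C@@H]1C=C(C)CC[C@@H]1C(C)=O | intermediate (not isolated)
9 | allyl cis-4,7-dimethyl-2-oxo-1,2,4a,5,6,8a-hexahydronaphthalene-1-carboxylate (4a-H and 8a-H β; C1 labile) | C=CCOC(=O)C1[C@@H]2C=C(C)CC[C@@H]2C(C)=CC1=O | intermediate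
10 | 1-[(trimethylsilyl)ethynyl]-1,2-benziodoxol-3(1H)-one (TMS-EBX) | C[Si](C)(C)C#CI1OC(=O)c2ccccc12 | starting material
11 | allyl 1β-ethynyl-4,7-dimethyl-2-oxo-1,2,4a,5,6,8a-hexahydronaphthalene-1α-carboxylate | C=CCOC(=O)[C@]1(C#C)[C@@H]2C=C(C)CC[C@@H]2C(C)=CC1=O | intermediate
12 | allyl 3β,4β-epoxy-1β-ethynyl-4,7-dimethyl-2-oxo-1,2,3,4,4a,5,6,8a-octahydronaphthalene-1α-carboxylate | C=CCOC(=O)[C@]1(C#C)[C@@H]2C=C(C)CC[C@@H]2[C@@]3(C)O[C@H]3C1=O | intermediate
13 | allyl 1β-ethynyl-4β-hydroxy-4,7-dimethyl-2-oxo-1,2,3,4,4a,5,6,8a-octahydronaphthalene-1α-carboxylate | C=CCOC(=O)[C@]1(C#C)[C@@H]2C=C(C)CC[C@@H]2[C@@](C)(O)CC1=O | intermediate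
14 | 1α-ethynyl-4β-hydroxy-4,7-dimethyl-3,4,4a,5,6,8a-hexahydronaphthalen-2(1H)-one | C#C[C@@H]1[C@@H]2C=C(C)CC[C@@H]2[C@@](C)(O)CC1=O | intermediate (not isolated)
15 | 1α-ethynyl-4,7-dimethyl-1,2,3,4,4a,5,6,8a-octahydronaphthalene-2α,4β-diol | C#C[C@@H]1[C@@H]2C=C(C)CC[C@@H]2[C@@](C)(O)C[C@@H]1O | intermediate
16 | but-2-yne-1,4-diol | OCC#CCO | starting material
17 | (E)-2-(tributylstannyl)but-2-ene-1,4-diol | CCCC[Sn](CCCC)(CCCC)/C(=C/CO)CO | intermediate
18 | (E)-1,4-bis(tert-butyldimethylsilyloxy)-2-(tributylstannyl)but-2-ene | CCCC[Sn](CCCC)(CCCC)/C(=C/CO[Si](C)(C)C(C)(C)C)CO[Si](C)(C)C(C)(C)C | intermediate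
19 | [1,4-bis(tert-butyldimethylsilyloxy)but-2-en-2-yl]lithium (silyloxymethyl groups cis) | [Li]/C(=C/CO[Si](C)(C)C(C)(C)C)CO[Si](C)(C)C(C)(C)C | intermediate (not isolated)
20 | (E)-4-(tert-butyldimethylsilyloxy)-2-[(tert-butyldimethylsilyloxy)methyl]but-2-enoic acid | OC(=O)/C(=C/CO[Si](C)(C)C(C)(C)C)CO[Si](C)(C)C(C)(C)C | intermediate
21 | mixed anhydride of 20 with 2,4,6-trichlorobenzoic acid | O=C(OC(=O)c1c(Cl)cc(Cl)cc1Cl)/C(=C/CO[Si](C)(C)C(C)(C)C)CO[Si](C)(C)C(C)(C)C | intermediate (not isolated)
22 | 1α-ethynyl-4β-hydroxy-4,7-dimethyl-1,2,3,4,4a,5,6,8a-octahydronaphthalen-2α-yl (E)-4-(tert-butyldimethylsilyloxy)-2-[(tert-butyldimethylsilyloxy)methyl]but-2-enoate | C#C[C@@H]1[C@@H]2C=C(C)CC[C@@H]2[C@@](C)(O)C[C@@H]1OC(=O)/C(=C/CO[Si](C)(C)C(C)(C)C)CO[Si](C)(C)C(C)(C)C | intermediate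
23 | 2-[2α-{(E)-4-(tert-butyldimethylsilyloxy)-2-[(tert-butyldimethylsilyloxy)methyl]but-2-enoyloxy}-4β-hydroxy-4,7-dimethyl-1,2,3,4,4a,5,6,8a-octahydronaphthalen-1α-yl]prop-2-enoic acid | C=C(C(=O)O)[C@@H]1[C@@H]2C=C(C)CC[C@@H]2[C@@](C)(O)C[C@@H]1OC(=O)/C(=C/CO[Si](C)(C)C(C)(C)C)CO[Si](C)(C)C(C)(C)C | intermediate
24 | 6β-hydroxy derivative of 23 (4β,6β-dihydroxy acid) | C=C(C(=O)O)[C@@H]1[C@@H]2C=C(C)[C@@H](O)C[C@@H]2[C@@](C)(O)C[C@@H]1OC(=O)/C(=C/CO[Si](C)(C)C(C)(C)C)CO[Si](C)(C)C(C)(C)C | intermediate
25 | 6β-acetoxy derivative of 23 (bis-silyl ether of the target) | C=C(C(=O)O)[C@@H]1[C@@H]2C=C(C)[C@@H](OC(C)=O)C[C@@H]2[C@@](C)(O)C[C@@H]1OC(=O)/C(=C/CO[Si](C)(C)C(C)(C)C)CO[Si](C)(C)C(C)(C)C | intermediate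
26 | 2-[6β-acetoxy-4β-hydroxy-2α-{(E)-4-hydroxy-2-(hydroxymethyl)but-2-enoyloxy}-4,7-dimethyl-1,2,3,4,4a,5,6,8a-octahydronaphthalen-1α-yl]prop-2-enoic acid (CNP0468194.4) | C=C(C(=O)O)[C@@H]1[C@@H]2C=C(C)[C@@H](OC(C)=O)C[C@@H]2[C@@](C)(O)C[C@@H]1OC(=O)/C(=C/CO)CO | target

**Step count and risks**

Total step count: 16. Longest linear sequence: 12 steps (steps 1, 2, 4, 5, 6, 7, 8, 12, 13, 14, 15, 16).

Steps most likely to fail:

Step 4. The hindered, α-substituted dienone may condense only slowly with the amine, so that conversion is poor or an uncatalysed background addition erodes the facial selectivity at C8a. Fallback (resolution instead of asymmetric catalysis): setting out from 4 and 7, the annulation is run under the classical achiral conditions of the tandem Michael/Horner–Wadsworth–Emmons reaction (Cs2CO3, MeCN, rt). This should give 8 together with the enantiomeric Michael adduct F1, and from them 9 together with the enantiomeric keto ester F2. Alkynylation as in step 5 converts the pair into 11 and the enantiomeric alkyne F3, which carry no labile centre and are separated by preparative chromatography on a chiral stationary phase. The fallback comes back to the route at 11.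

Step 8. The transient β,γ-ynone 14 may isomerise to the conjugated allenyl ketone (which also destroys the C1 configuration), or the terminal alkyne may tie up the palladium catalyst before the ketone is reduced. Fallback (a capped alkyne carried through the same ring B chemistry): setting out from 9, alkynylation with the triisopropylsilyl analogue of 10 (1,1,3,3-tetramethylguanidine, THF, rt, no fluoride) should give the silyl alkyne F4. Epoxidation and SmI2 reduction as in steps 6 and 7 give the silyl epoxy ketone F5 and the silyl ketol F6. The conditions of step 8 then give the silyl ynone F7 (not isolated), which has no acetylenic hydrogen and a shielded alkyne terminus, and from it the silyl diol F8. Bu4NF in THF removes the silyl cap and the fallback comes back to the route at 15.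

Step 13. Hydropalladation may lose its Markovnikov preference next to the branched C1 (linear acid), or hot formic acid may cleave silyl ethers or dehydrate the tertiary alcohol. Fallback (ketone and enol triflate instead of direct hydrocarboxylation): setting out from 22, (Ph3P)AuNTf2-catalysed hydration of the alkyne (dioxane/H2O, 50 °C) should give the methyl ketone F9. Kinetic deprotonation of its methyl group with KN(SiMe3)2 (2.2 equiv, the first equivalent taken by the tertiary alcohol) in the presence of PhNTf2 at −78 °C gives the enol triflate F10. Hydroxycarbonylation (Pd(OAc)2, PPh3, CO 1 atm, KOAc, DMF/H2O, rt) gives 23, where the fallback comes back to the route.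

**Further compounds**

F1 | step 4 | enantiomer of Michael adduct 8 | C=CCOC(=O)C(C(=O)CP(=O)(OCC)OCC)[C@H]1C=C(C)CC[C@H]1C(C)=O
F2 | step 4 | enantiomer of keto ester 9 | C=CCOC(=O)C1[C@H]2C=C(C)CC[C@H]2C(C)=CC1=O
F3 | step 4 | enantiomer of alkyne 11 | C=CCOC(=O)[C@@]1(C#C)[C@H]2C=C(C)CC[C@H]2C(C)=CC1=O
F4 | step 8 | allyl 4,7-dimethyl-2-oxo-1β-[(triisopropylsilyl)ethynyl]-1,2,4a,5,6,8a-hexahydronaphthalene-1α-carboxylate | C=CCOC(=O)[C@]1(C#C[Si](C(C)C)(C(C)C)C(C)C)[C@@H]2C=C(C)CC[C@@H]2C(C)=CC1=O
F5 | step 8 | 3β,4β-epoxide of F4 | C=CCOC(=O)[C@]1(C#C[Si](C(C)C)(C(C)C)C(C)C)[C@@H]2C=C(C)CC[C@@H]2[C@@]3(C)O[C@H]3C1=O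
F6 | step 8 | allyl 4β-hydroxy-4,7-dimethyl-2-oxo-1β-[(triisopropylsilyl)ethynyl]-1,2,3,4,4a,5,6,8a-octahydronaphthalene-1α-carboxylate | C=CCOC(=O)[C@]1(C#C[Si](C(C)C)(C(C)C)C(C)C)[C@@H]2C=C(C)CC[C@@H]2[C@@](C)(O)CC1=O
F7 | step 8 | 4β-hydroxy-4,7-dimethyl-1α-[(triisopropylsilyl)ethynyl]-3,4,4a,5,6,8a-hexahydronaphthalen-2(1H)-one | CC(C)[Si](C(C)C)(C(C)C)C#C[C@@H]1[C@@H]2C=C(C)CC[C@@H]2[C@@](C)(O)CC1=O
F8 | step 8 | 4,7-dimethyl-1α-[(triisopropylsilyl)ethynyl]-1,2,3,4,4a,5,6,8a-octahydronaphthalene-2α,4β-diol | CC(C)[Si](C(C)C)(C(C)C)C#C[C@@H]1[C@@H]2C=C(C)CC[C@@H]2[C@@](C)(O)C[C@@H]1O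
F9 | step 13 | 1α-acetyl analogue of 22 (methyl ketone) | CC(=O)[C@@H]1[C@@H]2C=C(C)CC[C@@H]2[C@@](C)(O)C[C@@H]1OC(=O)/C(=C/CO[Si](C)(C)C(C)(C)C)CO[Si](C)(C)C(C)(C)C
F10 | step 13 | 1α-[1-(trifluoromethylsulfonyloxy)ethenyl] analogue of 22 (enol triflate) | C=C(OS(=O)(=O)C(F)(F)F)[C@@H]1[C@@H]2C=C(C)CC[C@@H]2[C@@](C)(O)C[C@@H]1OC(=O)/C(=C/CO[Si](C)(C)C(C)(C)C)CO[Si](C)(C)C(C)(C)C
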